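# Grevirobstol B by double dithiane alkylation: synthesis design

## The problem

Grevirobstol B (11) is a 22-membered macrocycle in which two oxygenated benzene rings are joined twice, through a diaryl ether oxygen on one side and through an unbranched sixteen-carbon chain on the other. Ring A carries its hydroxyl at A1, the chain terminus C16 at A3 and the ether oxygen at A5, while ring B carries the ether oxygen at B1, hydroxyls at B2 and B4 and the other chain terminus C1 at B6. The molecule has no stereocentre and no alkene, so nothing has to be set and nothing in the substrate can steer a ring closure, and the real difficulty is the entropic cost of closing a large, flexible ring whose chain offers no functional handle. The ether oxygen at B1 sits between the B2 oxygen and the B6 alkyl group, so this aryl–O bond is flanked on both sides and is better made on small fragments than across a macrocycle. The three phenols are acidic and, on the 1,2,4-trioxygenated ring B in particular, prone to oxidation under basic conditions, so they must stay masked through every organometallic step and be released last under non-oxidising conditions. What makes a short route possible is that C1 and C16 are both benzylic: each can be carried as an aryl aldehyde carbon on B6 and A3, turned into a 2-aryl-1,3-dithiane and used as an acyl anion equivalent. C2 to C15, the fourteen carbons that separate them, bear nothing but hydrogen and can be bought as a single α,ω-difunctional piece.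

## Retrosynthesis

**11 from 10 (three O–CH3 bonds).** The phenols are masked as methyl ethers in trimethyl ether 10. Methyl is preferred to benzyl, whose benzylic O–CH2 protons would compete in the lithiation and which would be lost to nickel, and to MOM or silyl groups, which invite directed ortho-lithiation or migration. Methyl ethers are inert to n-BuLi at low temperature and to Raney Ni, and BBr3 removes them without touching the diaryl ether. The forward step has only to cleave three aryl methyl ethers.

**10 from 9 (four C–S bonds).** The methylenes C1 and C16 of 10 are traced back to the spiro-dithiane carbons of macrocycle 9. The dithianes are traceless: nickel desulfurisation replaces them by hydrogen directly, so no ketone stage and no separate deoxygenation are needed. The forward reaction must hydrogenolyse C–S bonds without cleaving the Ar–O–Ar bond.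

**9 from 5 and 6 (C1–C2 and C15–C16).** Both chain–benzylic bonds are cut at once, giving bis(dithiane) 5 and 1,14-dibromotetradecane 6; in the forward direction the reaction passes through dianion 7 and the monoalkylated bromide 8. A cut inside the chain, for instance at C8–C9 by metathesis, would need handles in the chain that must later be erased, and closing the ring at O–B1 would place the most hindered bond formation in the macrocyclisation. The benzylic positions are the only two chain carbons that the arenes can activate, and cutting there leaves the C14 segment as a catalogue compound. The precursor shrinks to a C17 diaryl ether with two identical functional groups. The forward step must deprotonate both dithiane C–H bonds in preference to aryl C–H bonds and must close the ring in preference to chain growth.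

**5 from 3 and 4 (four C–S bonds).** The two dithianes are made together from dialdehyde 3 and propane-1,3-dithiol 4 by acid-catalysed thioacetalisation, which asks nothing of the substrate beyond two free aldehydes.

**3 from 1 and 2 (O–B1).** The ether is cut on the ring B side, giving phenol 1 (ring A, with its oxygen) and aryl bromide 2 (ring B). In this polarity the nucleophile is an unhindered meta-substituted phenol, and the hindered partner is a bromide whose ortho-formyl group assists copper insertion. The opposite polarity would need a chelating salicylaldehyde with two ortho substituents as the O-nucleophile. Both fragments already carry every oxygen and the future C1 and C16 at the aldehyde level, so no redox or regiochemical adjustment follows.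

## Roads not taken

Alternative 1: ring B built inside the macrocycle by Michael–Claisen annulation. The cut removes B1–B6 and B2–B3, so ring B and the macrocycle would arise together. In the forward step NaOMe would deprotonate the aryloxymalonate A2, whose malonate carbon would add to the β-carbon of the enone at the far end of its own chain and so close the 22-membered ring; the methyl ketone enolate formed in that addition would then condense with one ester to give the cyclohexane-1,3-dione A1. The merits are real: the hindered B1–O bond starts as a simple O-alkylation, the 1,2,4-oxygen pattern of ring B is generated by the annulation, and the closure is unimolecular. In these respects this road is better than the chosen plan. Its weak points are that a fully substituted malonate carbanion must add reversibly to a β-alkyl enone across a large ring, creating a quaternary carbon next to a tertiary one, while retro-Michael reaction, γ-deprotonation of the enone and intermolecular addition all compete before the Claisen step can trap the adduct. A1 then needs ester cleavage, decarboxylation and dehydrogenation to become aromatic, in the presence of an electron-rich ring A, and A2 requires the whole C16 chain to be built stepwise on ring A and capped with the enone. The chosen plan has to accept a hindered Ullmann coupling and a two-component closure; against that it sets five steps, two rings bought aromatic, no oxidation-state changes on ring B and a chain bought intact.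

Alternative 2: diaryl ether closed last by carbene O–H insertion. The cut is O–B1 as the final skeletal bond. In the forward step Rh2(OAc)4 would decompose the para-quinone diazide A4 to a carbenoid at B1, which would insert into an O–H bond of the resorcinol at the other chain end and rearomatise ring B to give A3. The hindered ether would form through a very reactive electrophile under neutral conditions, the two ring A hydroxyls are equivalent so there is no regiochemical question, and A3 needs only one demethylation, a shorter end-game than the two steps that follow the key step here. The weak points are that the carbenoid is short-lived and cannot wait for a 22-membered-ring conformer; at the dilution needed it is more likely to meet solvent, the chain C–H bonds or the nucleophilic carbons of the resorcinol (C-arylation, cyclopropanation). A4 would also have to be generated by diazotisation at B1 in a molecule whose free resorcinol is itself an excellent azo-coupling partner, and the chain linking the two arenes must again be assembled stepwise. The lithiated dithianes of the chosen plan persist for hours, so dilution costs nothing in lifetime; the chosen plan is weaker only in its longer deprotection end-game and its bimolecular first alkylation.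

Alternative 3: macrolactone contracted by palladium decarboxylative allylation. The cut is C2–C3, after inserting a CO2 link between them. In the forward step zerovalent palladium, as Pd(PPh3)4, would open the 24-membered allyl β-keto ester A6 to a π-allyl complex and a β-keto carboxylate; after loss of CO2 the ring B ketone enolate would recombine through C2 with the allyl terminus C3, giving the 22-membered ketone A5 with an (E)-C4=C5 alkene. Both ring-forming events are unimolecular, A6 would be closed by an acylketene macrolactonisation, a dependable way to large rings, and the contraction is mild and neutral. In control of oligomerisation this road is better. Its weak points are that after ionisation the enolate and the allyl cation are held together only by the long tether, so recombination at C5 (a 20-membered ring with a vinyl branch), protonation and intermolecular crossover are all open. A5 still carries a ketone and an alkene that cost two extra reductions, and A6 contains the same hindered diaryl ether, so the Ullmann problem is not avoided, and it needs a functionalised C12 chain and a β-keto acid equivalent on ring B. The chosen plan answers the oligomerisation risk with slow addition and reaches the saturated chain directly, in roughly half the number of steps.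

Key step: step 3

Assumption: compounds 1, 2, 4 and 6 are treated as catalogue compounds; the atom labels A1–A6, B1–B6 and C1–C16 defined in the first section are used throughout.

## Route

Step 1
Reactants: 1 3-hydroxy-5-methoxybenzaldehyde; 2 2-bromo-3,5-dimethoxybenzaldehyde
Product: 3 2-(3-formyl-5-methoxyphenoxy)-3,5-dimethoxybenzaldehyde
Conditions: CuI (10 mol%), N,N-dimethylglycine·HCl (30 mol%), Cs2CO3 (2.5 equiv), 1,4-dioxane, 100 °C
Reagents that add atoms: none
Why: Ullmann-type copper-catalysed diaryl ether synthesis; the ortho-formyl group of 2 assists insertion of monovalent copper into the flanked C–Br bond, the phenoxide of 1 is unhindered, and neither aldehyde is enolisable, so carbonate base is tolerated.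

Step 2
Reactants: 3 2-(3-formyl-5-methoxyphenoxy)-3,5-dimethoxybenzaldehyde; 4 propane-1,3-dithiol
Product: 5 2-{3-[2-(1,3-dithian-2-yl)-4,6-dimethoxyphenoxy]-5-methoxyphenyl}-1,3-dithiane
Conditions: 4 (2.4 equiv), BF3·OEt2 (cat.), CH2Cl2, 0 °C to rt
Reagents that add atoms: none
Why: Lewis-acid-catalysed thioacetalisation of both aryl aldehydes; methyl ethers and the diaryl ether are inert to catalytic BF3, and six-membered dithiane formation is strongly favoured.

Step 3
Reactants: 5 2-{3-[2-(1,3-dithian-2-yl)-4,6-dimethoxyphenoxy]-5-methoxyphenyl}-1,3-dithiane; 6 1,14-dibromotetradecane
Product: 9 macrocyclic C1/C16 bis(1,3-dithiane) of grevirobstol B trimethyl ether, via dilithiated bis(dithiane) 7 (not isolated), via monoalkylated lithio bromide 8 (not isolated)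
Conditions: n-BuLi (2.1 equiv), THF, −30 °C; then simultaneous slow addition of 7 and 6 (1.0 equiv) to THF (final ca. 2 mM), 0 °C to rt
Reagents that add atoms: none
Why: Corey–Seebach umpolung applied at both benzylic carbons: each dithiane C–H, acidified by two sulfur atoms and the attached arene, is far more acidic than any aryl C–H next to a methoxy group, so n-BuLi should give dianion 7 without ortho-lithiation. One carbanion of 7 then attacks a terminus of 6 in a bimolecular SN2 reaction, expected first at the less hindered ring A dithiane carbon to give 8, and the regioisomer alkylated first at C1 converges on the same product. The carbanion that is left displaces the tethered primary bromide in an exo-tet SN2 closure, which makes the second C–C bond and the 22-membered ring. The nearest established reaction type is the stapling of bis(2-aryl-1,3-dithiane) dianions by α,ω-dihalides in cyclophane synthesis, here stretched to a larger ring and a C14 partner. No stereocentre is formed. The selectivity that matters is ring closure over oligomerisation: feeding both components slowly and simultaneously keeps the stationary concentration of both chain ends low, and because the lithiated dithiane persists for hours, 8 can wait for a productive conformation. A primary bromide and a soft sulfur-stabilised carbanion favour substitution over elimination, and ring A carries no electron-withdrawing group, so aryl migration from oxygen to the ring B carbanion (Truce–Smiles) is not expected.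

Step 4
Reactants: 9 macrocyclic C1/C16 bis(1,3-dithiane) of grevirobstol B trimethyl ether
Product: 10 grevirobstol B trimethyl ether (OMe at A1, B2 and B4; saturated C1–C16 chain)
Conditions: Raney Ni (W-2, excess), EtOH/THF, reflux
Reagents that add atoms: none
Why: Mozingo desulfurisation; the four benzylic C–S bonds are hydrogenolysed by hydrogen-loaded nickel, while the aryl methyl ethers and the diaryl ether, which have no benzylic C–O bond, should survive at ethanol reflux.

Step 5
Reactants: 10 grevirobstol B trimethyl ether
Product: 11 grevirobstol B
Conditions: BBr3 (6 equiv), CH2Cl2, −78 °C to rt; then H2O, under argon
Reagents that add atoms: none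
Why: Lewis-acid demethylation of aryl methyl ethers; bromide attacks the methyl carbon of each boron-complexed ether, whereas the diaryl ether offers no sp3 carbon and is left intact, and an oxygen-free work-up protects the electron-rich ring B.

## Compound list

1 | 3-hydroxy-5-methoxybenzaldehyde | COc1cc(O)cc(C=O)c1 | starting material
2 | 2-bromo-3,5-dimethoxybenzaldehyde | COc1cc(OC)c(Br)c(C=O)c1 | starting material
3 | 2-(3-formyl-5-methoxyphenoxy)-3,5-dimethoxybenzaldehyde | COc1cc(Oc2c(OC)cc(OC)cc2C=O)cc(C=O)c1 | intermediate
4 | propane-1,3-dithiol | SCCCS | starting material
5 | 2-{3-[2-(1,3-dithian-2-yl)-4,6-dimethoxyphenoxy]-5-methoxyphenyl}-1,3-dithiane | COc1cc(Oc2c(OC)cc(OC)cc2C2SCCCS2)cc(c1)C1SCCCS1 | intermediate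
6 | 1,14-dibromotetradecane | BrCCCCCCCCCCCCCCBr | starting material
7 | dilithiated bis(dithiane), not isolated: 5 with lithium in place of hydrogen at both dithiane C2 carbons | COc1cc(Oc2c(OC)cc(OC)cc2C2([Li])SCCCS2)cc(c1)C1([Li])SCCCS1 | intermediate
8 | monoalkylated lithio bromide, not isolated: ring A dithiane C2 bears a 14-bromotetradecyl chain, ring B dithiane C2 bears lithium | COc1cc(Oc2c(OC)cc(OC)cc2C2([Li])SCCCS2)cc(c1)C1(CCCCCCCCCCCCCCBr)SCCCS1 | intermediate
9 | macrocyclic C1/C16 bis(1,3-dithiane) of grevirobstol B trimethyl ether (22-membered ring; C1 and C16 are each the C2 carbon of a spiro 1,3-dithiane) | COc1cc3cc(c1)Oc1c(OC)cc(OC)cc1C1(SCCCS1)CCCCCCCCCCCCCCC32SCCCS2 | intermediate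
10 | grevirobstol B trimethyl ether (OMe at A1, B2, B4) | COc1cc2cc(c1)Oc1c(OC)cc(OC)cc1CCCCCCCCCCCCCCCC2 | intermediate
11 | grevirobstol B (22-membered ring: ring A with OH at A1, chain at A3, ether O at A5; ring B with ether O at B1, OH at B2 and B4, chain at B6; saturated C16 chain; achiral) | Oc1cc2cc(c1)Oc1c(O)cc(O)cc1CCCCCCCCCCCCCCCC2 | target

## Step count and least certain steps

Total steps: 5. Longest linear sequence: 5 steps (1 → 3 → 5 → 9 → 10 → 11).

**Step 3 (key step).** The most likely failure is chain growth overtaking ring closure. The second alkylation is entropically disfavoured, and the anionic end of 8 can meet a second dibromide or the bromide end a second dianion. At millimolar dilution, partial protonation of the carbanions by adventitious moisture would also leave open-chain material.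

The fallback sets out from 5 and comes back at 10, replacing the two-component closure by a unimolecular ring-closing metathesis. Double lithiation of 5 as above and alkylation with an excess of 8-bromooct-1-ene F1, at ordinary concentration, should give the bis(oct-7-enyl) bis(dithiane) F2. Ring-closing metathesis of F2 with second-generation Grubbs catalyst in dilute toluene, with loss of ethene, should close the 22-membered ring at C8=C9, remote from all substituents, and give the macrocyclic alkene bis(dithiane) F3 as an E/Z mixture. Raney Ni under hydrogen should then remove the four C–S bonds of F3 and saturate its alkene in one operation, delivering 10. The thioacetal sulfur may slow the ruthenium carbene, so a higher catalyst loading is to be expected.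

**Step 1.** Insertion of copper into the C–Br bond of 2, flanked by the formyl and methoxy groups, may be slow. Hydrodebromination of 2 or base-induced degradation of the aldehydes could then compete.

The fallback sets out from 2 and comes back at 3, reversing the roles of the rings. Miyaura borylation of 2 (B2pin2, Pd(dppf)Cl2, KOAc, dioxane, 90 °C) should give 3,5-dimethoxy-2-(4,4,5,5-tetramethyl-1,3,2-dioxaborolan-2-yl)benzaldehyde F4. Oxidation of the C–B bond of F4 with N-methylmorpholine N-oxide, which leaves the aldehyde untouched, should give 2-hydroxy-3,5-dimethoxybenzaldehyde F5. Chan–Lam etherification of F5 with (3-formyl-5-methoxyphenyl)boronic acid F6, under Cu(OAc)2 catalysis in air with pyridine and 4 Å molecular sieves in CH2Cl2 at rt, should then give 3 at room temperature without strong base.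

**Step 4.** Hydrogenolysis may stall at the more hindered C1 dithiane next to the aryloxy group. Forcing the reaction with very active nickel could instead start to cleave the diaryl ether or saturate an arene.

The fallback sets out from 9 and comes back at 10 by way of the carbonyl compounds. Alkylative hydrolysis of both dithianes (MeI, CaCO3, aqueous MeCN, 60 °C), which does not oxidise the electron-rich rings, should give the macrocyclic 1,16-diketone trimethyl ether F7. Wolff–Kishner reduction of F7 under Huang–Minlon conditions (N2H4·H2O, KOH, diethylene glycol, up to 200 °C, under nitrogen) should convert both aryl ketones into methylenes and return 10. Any incidental O-demethylation in hot alkali is harmless, since step 5 removes the methyl ethers anyway.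

## Further compounds

F1 | step 3 | 8-bromooct-1-ene | C=CCCCCCCBr
F2 | step 3 | 2-(oct-7-en-1-yl)-2-{3-[2-(2-(oct-7-en-1-yl)-1,3-dithian-2-yl)-4,6-dimethoxyphenoxy]-5-methoxyphenyl}-1,3-dithiane | COc1cc(Oc2c(OC)cc(OC)cc2C2(CCCCCCC=C)SCCCS2)cc(c1)C1(CCCCCCC=C)SCCCS1
F3 | step 3 | macrocyclic C1/C16 bis(1,3-dithiane) with a C8=C9 alkene, trimethyl ether (E/Z mixture, both isomers serve) | COc1cc3cc(c1)Oc1c(OC)cc(OC)cc1C1(SCCCS1)CCCCCCC=CCCCCCCC32SCCCS2
F4 | step 1 | 3,5-dimethoxy-2-(4,4,5,5-tetramethyl-1,3,2-dioxaborolan-2-yl)benzaldehyde | COc1cc(OC)c(B2OC(C)(C)C(C)(C)O2)c(C=O)c1
F5 | step 1 | 2-hydroxy-3,5-dimethoxybenzaldehyde | COc1cc(OC)c(O)c(C=O)c1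
F6 | step 1 | (3-formyl-5-methoxyphenyl)boronic acid | COc1cc(C=O)cc(B(O)O)c1
F7 | step 4 | macrocyclic 1,16-diketone of grevirobstol B trimethyl ether | COc1cc2cc(c1)Oc1c(OC)cc(OC)cc1C(=O)CCCCCCCCCCCCCCC2=O
A1 | alternative 1 | macrocyclic methyl 1-aryloxy-2,4-dioxocyclohexane-1-carboxylate (racemic; one diastereomer drawn) | COC(=O)[C@@]12Oc3cc(OC)cc(c3)CCCCCCCCCCCCCCCC[C@H]1CC(=O)CC2=O
A2 | alternative 1 | dimethyl 2-{3-methoxy-5-[(17E)-19-oxoicos-17-en-1-yl]phenoxy}propanedioate | COC(=O)C(Oc1cc(OC)cc(CCCCCCCCCCCCCCCC/C=C/C(C)=O)c1)C(=O)OC
A3 | alternative 2 | grevirobstol B methyl ether at B2 | COc1cc(O)cc2c1Oc1cc(O)cc(c1)CCCCCCCCCCCCCCCC2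
A4 | alternative 2 | 4-diazo-5-[16-(3,5-dihydroxyphenyl)hexadecyl]-3-methoxycyclohexa-2,5-dien-1-one | COC1=CC(=O)C=C(CCCCCCCCCCCCCCCCc2cc(O)cc(O)c2)C1=[N+]=[N-]
A5 | alternative 3 | macrocyclic C1 ketone with (E)-C4=C5 alkene, trimethyl ether | COc1cc2cc(c1)Oc1c(OC)cc(OC)cc1C(=O)CC/C=C/CCCCCCCCCCC2
A6 | alternative 3 | 24-membered allyl β-keto ester macrolactone, trimethyl ether | COc1cc2cc(c1)Oc1c(OC)cc(OC)cc1C(=O)CC(=O)OC/C=C/CCCCCCCCCCC2
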